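The data come from a simulation on assumed constants; scatter was added.

Of the substrate charged, 88.3% is left in the ash run at 8.00 h; the missing part, spread over those hours, is a draw of 1.46 mM h⁻¹.

| flask | substrate | partner | free catalyst | remark | time |
|---|---|---|---|---|---|
| birch | 0.10 M | 0.18 M | 0.20 mM | run made earlier |  |
| oak | 0.10 M | 0.18 M | 0.13 mM | run made earlier |  |
| ash | 0.10 M | 0.18 M | 0.30 mM | run made earlier |  |
| elm | 0.10 M | 0.36 M | 0.20 mM | run made earlier |  |
| north-east | 0.10 M | 0.180 M | 0.20 mM | everything together at the start | 8.0 h |
| east | 0.10 M (fed, over 5.0 h) | 0.180 M | 0.20 mM | all else is in the flask from the start; the feed brings no volume worth counting | 8.0 h |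
| south-west | 0.10 M | 0.180 M (fed, over 5.0 h) | 0.20 mM | all else is in the flask from the start; the feed brings no volume worth counting | 8.0 h |

| run | time / h | target / % | substrate / % |
|---|---|---|---|
| birch | 0.667 | 1.0 | 99.9 |
| birch | 1.50 | 1.3 | 98.1 |
| birch | 3.00 | 3.0 | 96.4 |
| birch | 5.00 | 4.6 | 95.0 |
| oak | 0.667 | 1.5 | 99.7 |
| oak | 1.33 | 0.6 | 99.3 |
| oak | 3.00 | 1.2 | 98.3 |
| oak | 8.00 | 3.7 | 94.7 |
| ash | 1.00 | 0.7 | 98.1 |
| ash | 3.00 | 3.9 | 95.4 |
| ash | 5.00 | 7.3 | 93.3 |
| ash | 8.00 | 11.0 | 88.3 |
| elm | 2.00 | 0.4 | 98.8 |
| elm | 4.00 | 1.6 | 97.8 |
| elm | 6.00 | 2.9 | 97.3 |
| elm | 8.00 | 2.3 | 96.4 |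

(each reading ± 0.5 percentage points)

- the flask with the highest amount of target, in percent of the substrate charged ("all alike" if they lie within 1.5 percentage points) (north-east / east / south-west / all alike)
- final target, as a percentage of the substrate charged, in north-east
- final target, as a percentage of the substrate charged, in east
- final target, as a percentage of the substrate charged, in south-west

- what was read earlier has a scatter of 0.5 percentage points, one standard deviation

That draw times c(partner) over c(free catalyst) is the brake constant, 0.878 M h⁻¹ from ash. The oak run gives 0.917 M h⁻¹ and the elm run 0.810 M h⁻¹, so this reckoning takes the draw as the constant times c(free catalyst)/c(partner): partner inhibition.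

By this rule north-east draws 0.975 mM h⁻¹ and is reckoned to reach 7.80%. The rule has no substrate term, which is an assumption, since birch, oak, ash and elm share 0.10 M of substrate. East's feed of 20.0 mM h⁻¹ is far above that draw, so east is reckoned at the same 7.80%.

In south-west, c(partner) grows with the feed of 36.0 mM h⁻¹, so by the rule the draw falls as one over time and target grows with the logarithm of time. Run backwards, the rule's draw equals the feed at 0.135 h. Counting the partner fed up to then as turned to target and following the rule onward gives a high figure of 25.4%.

That start is the weak link: the earlier runs were charged with 0.18 M or 0.36 M of partner, and the rule is stretched far below that. Trusting the rule from 0.0180 M of partner fed on, reached at 0.500 h, and counting no target before, gives a low figure of 14.2%. This reckoning commits to that figure, with south-west ahead.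

The forecast names south-west, with 7.6%, 5.5% and 14% for north-east, east and south-west, noting “Partner must still be needed at very low levels”. Its east lies below the 7.80% reckoned here.

North-east, east and south-west give 7.48%, 7.30% and 15.5%, so south-west leads north-east by 8 percentage points against a margin of 1.5 points, and its figure lies between the low and the high reckoning.

    substrate + free catalyst → catalyst intermediate A (k = 7700 L mol⁻¹ h⁻¹)
    partner + catalyst intermediate A → catalyst intermediate B (k = 8000 L mol⁻¹ h⁻¹)
    catalyst intermediate B ⇌ by-product + catalyst intermediate C (K = 2.50 M, k = 310 h⁻¹)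
    catalyst intermediate C → free catalyst + target (k = 300 h⁻¹)
    partner + catalyst intermediate C ⇌ idle complex, settled at all times (K = 350 L mol⁻¹)

In north-east the parking constant times starting partner is 63, and at 8.00 h the idle complex, an off-cycle form, holds 95.8% of the catalyst against 1.59% in catalyst intermediate C. South-west has half of the turnover up to 8.0 h of the step from catalyst intermediate B to by-product and catalyst intermediate C behind it by 1.83 h, with 36.6% of its partner charge fed.

A neighbour of south-west holds 0.25 M of substrate. With 0.878 M h⁻¹ and no substrate term, the low figure's amount of target over that charge is 5.66%; the flask gives 6.30%.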